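The coupling partner is the limiting reagent of the flask, with 0.120 mM charged against 0.20 mM of starting material and 0.200 mM of second substrate, so its balance is the reckoning to write. By the steps thought possible, it is consumed into target, second product or quenched reagent, and target goes on to over-reaction product.

in all of them: starting material 0.20 mM
- larch: coupling partner 0.080 mM; second substrate 0.20 mM; protic impurity 0.0040 mM; catalyst 2 µM; run made earlier
- elm: coupling partner 0.18 mM; second substrate 0.20 mM; protic impurity 0.0040 mM; catalyst 2 µM; run made earlier
- maple: coupling partner 0.12 mM; second substrate 0.10 mM; protic impurity 0.0040 mM; catalyst 2 µM; run made earlier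
- flask: coupling partner 0.120 mM; second substrate 0.200 mM; protic impurity 0.00400 mM; catalyst 2.0 µM; time 15 min

- larch (time / min: target / %): 0.200: 23; 0.500: 26; 2.00: 25; 6.00: 22; 20.0: 18
- elm (time / min: target / %): 0.200: 47; 0.500: 56; 2.00: 56; 6.00: 49; 20.0: 36
- maple (time / min: target / %): 0.200: 34; 0.500: 43; 2.00: 47; 6.00: 43; 20.0: 33

(standard deviation of a reading: 1.5 percentage points)

- the analysis behind the earlier runs scatters by 1.5 percentage points, standard deviation
- steps thought possible: starting material + coupling partner + catalyst -> catalyst + target; second substrate + coupling partner + catalyst -> catalyst + second product; target -> over-reaction product; coupling partner + protic impurity -> quenched reagent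

1. when, up to 15 min, the flask holds most target
2. the amount of target, in percent of the starting material charged, at that time

The readings give a ladder of time scales. On the fastest rung, target in the elm run reads 47% at 0.200 min and 56% at 0.500 min, so coupling takes a fraction of a minute. On the slowest rung, target in the elm run falls from 56% at 2.00 min to 36% at 20.0 min. Read as first-order, that is 0.0245 min⁻¹, a lifetime of 40.8 min, far longer than coupling. The peak therefore serves as a reading of the balance.

My own reckoning counts the whole protic impurity as taken from the coupling partner, which leaves the usable coupling partner u, the charge minus the impurity, at 0.116 mM in the flask. The capture share φ is the peak target, in mM, divided by u. It reads 68.4% in the larch run and 63.6% in the elm run, both with the second substrate of the flask. Their mean is 66.0%, which puts the flask's peak at 38.3%, somewhere between 0.500 min and 2.00 min.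

The forecast gives 39% at 1 min: “Coupling finishes within about a minute”.

The flask peaks at 0.730 min with 37.7% of target.

    starting material + coupling partner + catalyst → catalyst + target (k = 3.10 × 10⁸ M⁻² s⁻¹)
    second substrate + coupling partner + catalyst → catalyst + second product (k = 1.40 × 10⁸ M⁻² s⁻¹)
    target → over-reaction product (k = 3.90 × 10⁻⁴ s⁻¹)
    coupling partner + protic impurity → quenched reagent (k = 51000 M⁻¹ s⁻¹)

In the flask at that time the coupling partner stands at 0.320% of its own charge, while 61.8% of the starting material remains. The flask's own φ comes to 65.0%. The neighbour with 0.34 mM of starting material has the same u, so the mean φ gives it 22.5% of its charge. It stores 26.2%, a capture share of 76.8%.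

The readings were computed from invented constants; noise was put on by code.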